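Retrosynthesis: after removing four O-benzyl groups and the C3 hydroxyl, ring C is cut at O1–C8a, C4–C4a and O1–C2. This separates ring A, as 3,5-bis(benzyloxy)benzyne, from an arylpropiolic acid that already holds rings B, D and E.
Enabling feature: in ring A, O1 (on C8a) and carbonyl carbon C4 (on C4a) sit on adjacent carbons, and the C5 oxygen stands directly beside C4a. A 3-alkoxyaryne produces exactly this contiguous pattern when it takes up the oxygen and the acyl carbon of a carboxylate.
The acid goes back to a ring-B aldehyde: the formyl carbon becomes C2, CBr4 supplies C3 and CO2 supplies C4. Ring D is cut at C11–O and C10–O into an aryl glycidyl ether (from ferulic acid) and 3,4-dihydroxybenzaldehyde.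
Forward order: ring D closes first (epoxide opening by the meta oxygen, Mitsunobu closure by the para oxygen). The aldehyde then becomes the propiolic acid, ring C forms in the aryne cascade, and C3 hydroxylation and hydrogenolysis finish the route.
Stereochemistry: one Sharpless epoxidation with L-(+)-tartrate sets both centres as 2S,3S. Two SN2 inversions turn them into the trans 10R,11R dioxane, and no later step touches them.
Key step: step 13

Remark: flavonolignan numbering is used (rings A and C carry O1 to C8a, ring B is the catechol ring on C2, ring D is the dioxane with C10 bearing CH2O and benzylic C11 bearing the guaiacyl ring E); 10R,11R equals (2R,3R) in benzodioxine numbering, and ferulic acid, 3,4-dihydroxybenzaldehyde and 3,5-bis(benzyloxy)phenol are taken as purchasable.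

Step 1
Reactants: 1 ferulic acid
Product: 2 benzyl (E)-3-[4-(benzyloxy)-3-methoxyphenyl]prop-2-enoate
Conditions: BnBr (2.4 equiv), K2CO3 (3 equiv), DMF, 60 °C
Reagents that add atoms: benzyl bromide, BrCc1ccccc1
Why: Carbonate ionises both the carboxylic acid and the phenol, and each anion displaces bromide from benzyl bromide (Williamson-type SN2 O-alkylation), so a single operation gives the ester needed for reduction and the benzyl ether that lasts to the final hydrogenolysis.

Step 2
Reactants: 2 benzyl (E)-3-[4-(benzyloxy)-3-methoxyphenyl]prop-2-enoate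
Product: 3 (E)-3-[4-(benzyloxy)-3-methoxyphenyl]prop-2-en-1-ol (O-benzylconiferyl alcohol)
Conditions: iBu2AlH (3 equiv), CH2Cl2, −78 → 0 °C; aq. potassium sodium tartrate
Reagents that add atoms: none
Why: Hydride reduction of an α,β-unsaturated ester with iBu2AlH proceeds by two 1,2-additions to the allylic alcohol, leaving the E double bond and the aryl benzyl ether untouched.

Step 3
Reactants: 3 (E)-3-[4-(benzyloxy)-3-methoxyphenyl]prop-2-en-1-ol
Product: 4 {(2S,3S)-3-[4-(benzyloxy)-3-methoxyphenyl]oxiran-2-yl}methanol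
Conditions: Ti(OiPr)4 (10 mol %), L-(+)-diisopropyl tartrate (12 mol %), t-BuOOH (2 equiv, decane), 4 Å MS, CH2Cl2, −20 °C; aq. NaOH/NaCl work-up at 0 °C
Reagents that add atoms: tert-butyl hydroperoxide, CC(C)(C)OO
Why: Sharpless asymmetric epoxidation: the titanium L-(+)-tartrate complex binds the allylic alcohol and the hydroperoxide and passes oxygen to the alkene face that turns E-allylic alcohols into 2S,3S-epoxy alcohols, so the tartrate sets both stereocentres at once while the E geometry fixes their trans relation, and sieves, low temperature and a basic work-up protect the electron-rich, acid-labile epoxide.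

Step 4
Reactants: 4 {(2S,3S)-3-[4-(benzyloxy)-3-methoxyphenyl]oxiran-2-yl}methanol
Product: 5 (2S,3S)-2-[(benzyloxy)methyl]-3-[4-(benzyloxy)-3-methoxyphenyl]oxirane
Conditions: NaH (1.2 equiv), BnBr (1.2 equiv), THF–DMF, 0 °C → rt
Reagents that add atoms: benzyl bromide, BrCc1ccccc1
Why: Williamson etherification of the primary alkoxide with benzyl bromide is fast at 0 °C in an aprotic medium, where Payne migration of the epoxide does not compete, and it leaves both stereocentres unchanged.

Step 5
Reactants: 6 3,4-dihydroxybenzaldehyde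
Product: 7 4-(allyloxy)-3-hydroxybenzaldehyde
Conditions: allyl bromide (1.05 equiv), NaHCO3 (1.5 equiv), DMF, 40 °C
Reagents that add atoms: allyl bromide, C=CCBr
Why: The hydroxyl para to the formyl group is clearly the more acidic one, so the weak base NaHCO3 ionises it selectively and Williamson allylation with one equivalent of allyl bromide leaves the 3-OH free.

Step 6
Reactants: 5 (2S,3S)-2-[(benzyloxy)methyl]-3-[4-(benzyloxy)-3-methoxyphenyl]oxirane; 7 4-(allyloxy)-3-hydroxybenzaldehyde
Product: 8 4-(allyloxy)-3-{(1R,2S)-3-(benzyloxy)-1-[4-(benzyloxy)-3-methoxyphenyl]-2-hydroxypropoxy}benzaldehyde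
Conditions: 7 (1.3 equiv), Cs2CO3 (0.3 equiv), DMF, 80 °C
Reagents that add atoms: none
Why: Base-catalysed SN2 opening of an aryl-substituted epoxide by a phenoxide goes to the benzylic carbon C11 (activated by ring E, whereas C10 is deactivated inductively by the CH2OBn group) with inversion from S to R, C10 keeps its S configuration as the free carbinol, and the absence of any acid avoids ionisation of the electron-rich benzylic centre.

Step 7
Reactants: 8 4-(allyloxy)-3-{(1R,2S)-3-(benzyloxy)-1-[4-(benzyloxy)-3-methoxyphenyl]-2-hydroxypropoxy}benzaldehyde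
Product: 9 3-{(1R,2S)-3-(benzyloxy)-1-[4-(benzyloxy)-3-methoxyphenyl]-2-hydroxypropoxy}-4-hydroxybenzaldehyde
Conditions: Pd(PPh3)4 (3 mol %), morpholine (5 equiv), THF, rt
Reagents that add atoms: none
Why: Tsuji–Trost-type deallylation: zerovalent palladium ionises only the allyl aryl ether to a π-allyl complex, which morpholine intercepts, so the benzyl ethers, the aldehyde, the secondary alcohol and both stereocentres are left as they are.

Step 8
Reactants: 9 3-{(1R,2S)-3-(benzyloxy)-1-[4-(benzyloxy)-3-methoxyphenyl]-2-hydroxypropoxy}-4-hydroxybenzaldehyde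
Product: 10 (2R,3R)-2-[(benzyloxy)methyl]-3-[4-(benzyloxy)-3-methoxyphenyl]-2,3-dihydro-1,4-benzodioxine-6-carbaldehyde
Conditions: PPh3 (1.5 equiv), DIAD (1.5 equiv), THF (0.02 M), 0 °C → rt
Reagents that add atoms: none
Why: Intramolecular Mitsunobu etherification: the acidic para-formyl phenol protonates the phosphine–azodicarboxylate adduct, the C10 hydroxyl becomes an oxyphosphonium leaving group and the phenoxide displaces it 6-exo-tet with inversion (S to R), which closes ring D as the trans 10R,11R isomer.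

Step 9
Reactants: 10 (2R,3R)-2-[(benzyloxy)methyl]-3-[4-(benzyloxy)-3-methoxyphenyl]-2,3-dihydro-1,4-benzodioxine-6-carbaldehyde
Product: 11 (2R,3R)-2-[(benzyloxy)methyl]-3-[4-(benzyloxy)-3-methoxyphenyl]-6-(2,2-dibromoethenyl)-2,3-dihydro-1,4-benzodioxine
Conditions: CBr4 (2 equiv), PPh3 (4 equiv), CH2Cl2, 0 °C
Reagents that add atoms: carbon tetrabromide, BrC(Br)(Br)Br
Why: First stage of the Corey–Fuchs homologation, a Wittig reaction of the ylide Ph3P=CBr2 formed in situ with a non-enolisable aromatic aldehyde under essentially neutral conditions that the ethers tolerate.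

Step 10
Reactants: 11 (2R,3R)-2-[(benzyloxy)methyl]-3-[4-(benzyloxy)-3-methoxyphenyl]-6-(2,2-dibromoethenyl)-2,3-dihydro-1,4-benzodioxine
Product: 13 3-{(2R,3R)-2-[(benzyloxy)methyl]-3-[4-(benzyloxy)-3-methoxyphenyl]-2,3-dihydro-1,4-benzodioxin-6-yl}prop-2-ynoic acid, via lithium acetylide 12 (not isolated)
Conditions: n-BuLi (2.2 equiv), THF, −78 °C; CO2 (g), −78 °C → rt; 1 M HCl
Reagents that add atoms: carbon dioxide, O=C=O
Why: Second stage of the Corey–Fuchs sequence: n-BuLi effects bromine–lithium exchange, loss of LiBr with rearrangement and deprotonation to acetylide 12, whose carboxylation with CO2 is a standard way to arylpropiolic acids, and at −78 °C these events outrun any metalation of the benzyl ethers.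

Step 11
Reactants: 14 3,5-bis(benzyloxy)phenol
Product: 15 3,5-bis(benzyloxy)-2-bromophenol
Conditions: NBS (1.0 equiv), iPr2NH (10 mol %), CH2Cl2, −78 → 0 °C
Reagents that add atoms: N-bromosuccinimide, O=C1CCC(=O)N1Br
Why: Electrophilic aromatic bromination of a highly activated phenol: the amine-modified NBS is guided by hydrogen bonding to the position ortho to OH, which is also para to one benzyloxy group and less crowded than C4 between two benzyloxy groups, and one equivalent at low temperature limits dibromination.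

Step 12
Reactants: 15 3,5-bis(benzyloxy)-2-bromophenol
Product: 18 3,5-bis(benzyloxy)-2-(trimethylsilyl)phenyl trifluoromethanesulfonate, via aryl trimethylsilyl ether 16 (not isolated), via lithium 2-silylphenoxide 17 (not isolated)
Conditions: (Me3Si)2NH, THF, reflux, then evaporate; n-BuLi (1.1 equiv), THF, −100 → −78 °C; Tf2O (1.2 equiv), −100 °C → rt
Reagents that add atoms: hexamethyldisilazane, C[Si](C)(C)N[Si](C)(C)C; trifluoromethanesulfonic anhydride, O=S(=O)(OS(=O)(=O)C(F)(F)F)C(F)(F)F
Why: Established route to o-silylaryl triflates: O-silylation to 16, bromine–lithium exchange (much faster at −100 °C than benzylic deprotonation) followed by a retro-Brook O-to-C silyl shift to phenoxide 17, and O-triflation with Tf2O.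

Step 13
Reactants: 13 3-{(2R,3R)-2-[(benzyloxy)methyl]-3-[4-(benzyloxy)-3-methoxyphenyl]-2,3-dihydro-1,4-benzodioxin-6-yl}prop-2-ynoic acid; 18 3,5-bis(benzyloxy)-2-(trimethylsilyl)phenyl trifluoromethanesulfonate
Product: 21 5,7-bis(benzyloxy)-2-{(2R,3R)-2-[(benzyloxy)methyl]-3-[4-(benzyloxy)-3-methoxyphenyl]-2,3-dihydro-1,4-benzodioxin-6-yl}-4H-chromen-4-one, via 3,5-bis(benzyloxy)benzyne 19 (not isolated), via o-hydroxyaryl ynone 20 (not isolated)
Conditions: 18 (1.5 equiv), CsF (4 equiv), THF, 125 °C (sealed tube)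
Reagents that add atoms: none
Why: Fluoride attacks silicon in 18 and triflate departs, releasing aryne 19 slowly because CsF is sparingly soluble in THF; the caesium carboxylate of 13 adds through oxygen, the aryl anion so formed attacks its own ester carbonyl (4-exo-trig), and the strained four-membered alkoxide opens to the o-acyl phenoxide of 20, a net insertion of the aryne into the acid C–O bond that makes C8a–O1 and C4a–C4. The closest known reaction type is exactly this fluoride-induced C–O insertion of arynes into carboxylic acids, which with 3-arylpropiolic acids runs on to flavones. Ring C, the only ring formed, closes by 6-endo-dig oxa-Michael addition of phenoxide O1 to the ynone β-carbon C2, and the resulting vinyl anion picks up the proton first carried by the acid to become C3–H. No stereocentre is created, and C10 and C11 lie far from the reacting atoms and carry no acidic hydrogen. The step needs regioselective addition to the aryne: the benzyloxy group next to the triple bond distorts the aryne and stabilises negative charge on the adjacent carbon inductively, so oxygen bonds to the remote aryne carbon (future C8a) and the acyl group ends on the carbon beside C5–OBn (future C4a). Chemoselectivity rests on full benzylation, which leaves the acid as the only protic nucleophile, while the high temperature favours the acyl shift over protonation of the aryl anion and the aprotic medium favours 6-endo over 5-exo (aurone) closure.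

Step 14
Reactants: 21 5,7-bis(benzyloxy)-2-{(2R,3R)-2-[(benzyloxy)methyl]-3-[4-(benzyloxy)-3-methoxyphenyl]-2,3-dihydro-1,4-benzodioxin-6-yl}-4H-chromen-4-one
Product: 23 5,7-bis(benzyloxy)-2-{(2R,3R)-2-[(benzyloxy)methyl]-3-[4-(benzyloxy)-3-methoxyphenyl]-2,3-dihydro-1,4-benzodioxin-6-yl}-3-hydroxy-4H-chromen-4-one, via flavone 2,3-epoxide 22 (not isolated)
Conditions: dimethyldioxirane (0.07 M in acetone, 3 equiv), CH2Cl2, 0 °C; then p-TsOH·H2O (10 mol %), rt
Reagents that add atoms: dimethyldioxirane, CC1(C)OO1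
Why: Dimethyldioxirane epoxidises the C2=C3 bond of the flavone, and acid opens epoxide 22 at C2 (cation stabilised by O1 and ring B) with loss of H3 to restore the pyranone as the 3-hydroxy compound, a known hydroxylation of perbenzylated flavones in which the transient epoxide stereocentres disappear again.

Step 15
Reactants: 23 5,7-bis(benzyloxy)-2-{(2R,3R)-2-[(benzyloxy)methyl]-3-[4-(benzyloxy)-3-methoxyphenyl]-2,3-dihydro-1,4-benzodioxin-6-yl}-3-hydroxy-4H-chromen-4-one
Product: 24 2,3-dehydrosilybin A, 3,5,7-trihydroxy-2-[(2R,3R)-3-(4-hydroxy-3-methoxyphenyl)-2-(hydroxymethyl)-2,3-dihydro-1,4-benzodioxin-6-yl]-4H-chromen-4-one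
Conditions: H2 (1 atm), 10% Pd/C, THF–MeOH, rt
Reagents that add atoms: none
Why: Catalytic hydrogenolysis cleaves the four O-benzyl groups, whereas the pyranone double bond and the ring-D benzylic C11–O bond (secondary, hindered and tied into a ring) react far more slowly, so stopping after uptake of four equivalents of H2 should give the target with C10 and C11 intact.

Compound list
1 | ferulic acid | COc1cc(/C=C/C(=O)O)ccc1O | starting material
2 | benzyl (E)-3-[4-(benzyloxy)-3-methoxyphenyl]prop-2-enoate | COc1cc(/C=C/C(=O)OCc2ccccc2)ccc1OCc1ccccc1 | intermediate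
3 | (E)-3-[4-(benzyloxy)-3-methoxyphenyl]prop-2-en-1-ol | COc1cc(/C=C/CO)ccc1OCc1ccccc1 | intermediate
4 | {(2S,3S)-3-[4-(benzyloxy)-3-methoxyphenyl]oxiran-2-yl}methanol | COc1cc([C@@H]2O[C@H]2CO)ccc1OCc1ccccc1 | intermediate
5 | (2S,3S)-2-[(benzyloxy)methyl]-3-[4-(benzyloxy)-3-methoxyphenyl]oxirane | COc1cc([C@@H]2O[C@H]2COCc2ccccc2)ccc1OCc1ccccc1 | intermediate
6 | 3,4-dihydroxybenzaldehyde | O=Cc1ccc(O)c(O)c1 | starting material
7 | 4-(allyloxy)-3-hydroxybenzaldehyde | C=CCOc1ccc(C=O)cc1O | intermediate
8 | 4-(allyloxy)-3-{(1R,2S)-3-(benzyloxy)-1-[4-(benzyloxy)-3-methoxyphenyl]-2-hydroxypropoxy}benzaldehyde | COc1cc([C@@H](Oc2cc(C=O)ccc2OCC=C)[C@@H](O)COCc2ccccc2)ccc1OCc1ccccc1 | intermediate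
9 | 3-{(1R,2S)-3-(benzyloxy)-1-[4-(benzyloxy)-3-methoxyphenyl]-2-hydroxypropoxy}-4-hydroxybenzaldehyde | COc1cc([C@@H](Oc2cc(C=O)ccc2O)[C@@H](O)COCc2ccccc2)ccc1OCc1ccccc1 | intermediate
10 | (2R,3R)-2-[(benzyloxy)methyl]-3-[4-(benzyloxy)-3-methoxyphenyl]-2,3-dihydro-1,4-benzodioxine-6-carbaldehyde | COc1cc([C@H]2Oc3cc(C=O)ccc3O[C@@H]2COCc2ccccc2)ccc1OCc1ccccc1 | intermediate
11 | (2R,3R)-2-[(benzyloxy)methyl]-3-[4-(benzyloxy)-3-methoxyphenyl]-6-(2,2-dibromoethenyl)-2,3-dihydro-1,4-benzodioxine | COc1cc([C@H]2Oc3cc(C=C(Br)Br)ccc3O[C@@H]2COCc2ccccc2)ccc1OCc1ccccc1 | intermediate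
12 | lithium acetylide of the (2R,3R)-benzodioxine (6-lithioethynyl compound) | COc1cc([C@H]2Oc3cc(C#C[Li])ccc3O[C@@H]2COCc2ccccc2)ccc1OCc1ccccc1 | intermediate
13 | 3-{(2R,3R)-2-[(benzyloxy)methyl]-3-[4-(benzyloxy)-3-methoxyphenyl]-2,3-dihydro-1,4-benzodioxin-6-yl}prop-2-ynoic acid | COc1cc([C@H]2Oc3cc(C#CC(=O)O)ccc3O[C@@H]2COCc2ccccc2)ccc1OCc1ccccc1 | intermediate
14 | 3,5-bis(benzyloxy)phenol | Oc1cc(OCc2ccccc2)cc(OCc2ccccc2)c1 | starting material
15 | 3,5-bis(benzyloxy)-2-bromophenol | Oc1cc(OCc2ccccc2)cc(OCc2ccccc2)c1Br | intermediate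
16 | [3,5-bis(benzyloxy)-2-bromophenoxy]trimethylsilane | C[Si](C)(C)Oc1cc(OCc2ccccc2)cc(OCc2ccccc2)c1Br | intermediate
17 | lithium 3,5-bis(benzyloxy)-2-(trimethylsilyl)phenoxide | [Li+].[O-]c1cc(OCc2ccccc2)cc(OCc2ccccc2)c1[Si](C)(C)C | intermediate
18 | 3,5-bis(benzyloxy)-2-(trimethylsilyl)phenyl trifluoromethanesulfonate | C[Si](C)(C)c1c(OCc2ccccc2)cc(OCc2ccccc2)cc1OS(=O)(=O)C(F)(F)F | intermediate
19 | 3,5-bis(benzyloxy)benzyne (1,2-didehydro-3,5-bis(benzyloxy)benzene) | C1#CC(OCc2ccccc2)=CC(OCc2ccccc2)=C1 | intermediate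
20 | 1-[2,4-bis(benzyloxy)-6-hydroxyphenyl]-3-{(2R,3R)-2-[(benzyloxy)methyl]-3-[4-(benzyloxy)-3-methoxyphenyl]-2,3-dihydro-1,4-benzodioxin-6-yl}prop-2-yn-1-one (present as its caesium phenoxide) | COc1cc([C@H]2Oc3cc(C#CC(=O)c4c(O)cc(OCc5ccccc5)cc4OCc4ccccc4)ccc3O[C@@H]2COCc2ccccc2)ccc1OCc1ccccc1 | intermediate
21 | 5,7-bis(benzyloxy)-2-{(2R,3R)-2-[(benzyloxy)methyl]-3-[4-(benzyloxy)-3-methoxyphenyl]-2,3-dihydro-1,4-benzodioxin-6-yl}-4H-chromen-4-one | COc1cc([C@H]2Oc3cc(-c4cc(=O)c5c(OCc6ccccc6)cc(OCc6ccccc6)cc5o4)ccc3O[C@@H]2COCc2ccccc2)ccc1OCc1ccccc1 | intermediate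
22 | 2,3-epoxide of flavone 21 (both epoxide diastereomers, ring D unchanged 2R,3R) | COc1cc([C@H]2Oc3cc(C45OC4C(=O)c4c(OCc6ccccc6)cc(OCc6ccccc6)cc4O5)ccc3O[C@@H]2COCc2ccccc2)ccc1OCc1ccccc1 | intermediate
23 | 5,7-bis(benzyloxy)-2-{(2R,3R)-2-[(benzyloxy)methyl]-3-[4-(benzyloxy)-3-methoxyphenyl]-2,3-dihydro-1,4-benzodioxin-6-yl}-3-hydroxy-4H-chromen-4-one | COc1cc([C@H]2Oc3cc(-c4oc5cc(OCc6ccccc6)cc(OCc6ccccc6)c5c(=O)c4O)ccc3O[C@@H]2COCc2ccccc2)ccc1OCc1ccccc1 | intermediate
24 | 2,3-dehydrosilybin A | COc1cc([C@H]2Oc3cc(-c4oc5cc(O)cc(O)c5c(=O)c4O)ccc3O[C@@H]2CO)ccc1O | target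

Total step count: 15. Longest linear sequence: 12 (steps 1–4, 6–10, 13–15).

Steps most likely to fail

Step 13. At 125 °C the propiolate may lose CO2. The aryl anion may be protonated before the acyl shift, so that the sequence stops at the aryl ester. The aryne may also be consumed by self-reaction. The fallback gives up the aryne and builds ring C from a chalcone; it sets out from aldehyde 10 and returns at flavone 21. Claisen–Schmidt condensation of 10 with commercial 1-[2,4-bis(benzyloxy)-6-hydroxyphenyl]ethan-1-one F1 (KOH, EtOH, rt) should give the (E)-2'-hydroxychalcone F2. Heating F2 with I2 (10 mol %) in DMSO at 120 °C should then close O1–C2 by oxa-Michael addition and dehydrogenate the flavanone to 21.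

Step 3. The titanium Lewis acid may promote solvolysis of the electron-rich epoxide by isopropanol or tert-butanol during the reaction or the work-up, with loss of material and of enantiopurity. The fallback avoids any Lewis acid; it sets out from allylic alcohol 3 and returns at epoxy ether 5, so step 4 is no longer needed. Benzylation of 3 (NaH, BnBr, THF) gives (E)-1-(benzyloxy)-4-[3-(benzyloxy)prop-1-enyl]-2-methoxybenzene F3. F3 is then submitted to Shi epoxidation with the L-fructose-derived enantiomer of the Shi ketone (30 mol %), KHSO5 (as 2KHSO5·KHSO4·K2SO4) and K2CO3 buffer near pH 10.5 in MeCN–dimethoxymethane–H2O at 0 °C. The D-fructose ketone converts E-aryl alkenes into R,R epoxides, so its mirror image should deliver the S,S epoxide 5.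

Step 14. The enone double bond is a sluggish acceptor, so excess dioxirane may oxidise benzylic C–H bonds (the benzyl ethers and C11–H) or the electron-rich rings before epoxidation is complete. The fallback replaces electrophilic oxidation by C3 metalation; it sets out from flavone 21 and returns at flavonol 23. LiN(iPr)2 in THF at −78 °C should give the 3-lithioflavone F4, and B(OMe)3 should convert it into the dimethyl flavon-3-ylboronate F5. H2O2 in AcOH–THF at 0 °C then oxidises the C–B bond to the 3-hydroxyl of 23.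

Further compounds
F1 | step 13 | 1-[2,4-bis(benzyloxy)-6-hydroxyphenyl]ethan-1-one (bought partner) | CC(=O)c1c(O)cc(OCc2ccccc2)cc1OCc1ccccc1
F2 | step 13 | (E)-1-[2,4-bis(benzyloxy)-6-hydroxyphenyl]-3-{(2R,3R)-2-[(benzyloxy)methyl]-3-[4-(benzyloxy)-3-methoxyphenyl]-2,3-dihydro-1,4-benzodioxin-6-yl}prop-2-en-1-one | COc1cc([C@H]2Oc3cc(/C=C/C(=O)c4c(O)cc(OCc5ccccc5)cc4OCc4ccccc4)ccc3O[C@@H]2COCc2ccccc2)ccc1OCc1ccccc1
F3 | step 3 | (E)-1-(benzyloxy)-4-[3-(benzyloxy)prop-1-enyl]-2-methoxybenzene | COc1cc(/C=C/COCc2ccccc2)ccc1OCc1ccccc1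
F4 | step 14 | 3-lithio derivative of flavone 21 | COc1cc([C@H]2Oc3cc(-c4oc5cc(OCc6ccccc6)cc(OCc6ccccc6)c5c(=O)c4[Li])ccc3O[C@@H]2COCc2ccccc2)ccc1OCc1ccccc1
F5 | step 14 | dimethyl boronate at C3 of flavone 21 | COc1cc([C@H]2Oc3cc(-c4oc5cc(OCc6ccccc6)cc(OCc6ccccc6)c5c(=O)c4B(OC)OC)ccc3O[C@@H]2COCc2ccccc2)ccc1OCc1ccccc1
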